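Target forms first and erodes later.

| setting | Wednesday's | Monday's | Sunday's | autumn | spring |
|---|---|---|---|---|---|
| substrate | 0.020 M | 0.020 M | 0.020 M | 0.020 M | 0.020 M |
| partner | 0.033 M | 0.049 M | 0.056 M | 0.0300 M | 0.0750 M |
| free catalyst | 0.20 mM | 0.20 mM | 0.20 mM | 0.20 mM | 0.20 mM |
| remark | run made earlier | run made earlier | run made earlier |  |  |
| time |  |  |  | 30 min | 30 min |

| run | time / min | substrate / % | catalyst intermediate B / % | isomer of the product / % | catalyst intermediate C / % | target / % |
|---|---|---|---|---|---|---|
| Wednesday's | 1.50 | 91 | 1 | 0 | 0 | 8 |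
| Wednesday's | 3.00 | 84 | 0 | 3 | 1 | 18 |
| Wednesday's | 6.00 | 65 | 1 | 0 | 0 | 29 |
| Wednesday's | 12.0 | 43 | 1 | 0 | 0 | 56 |
| Wednesday's | 20.0 | 18 | 0 | 2 | 1 | 81 |
| Monday's | 4.00 | 73 | 0 | 3 | 0 | 28 |
| Monday's | 8.00 | 48 | 1 | 1 | 1 | 56 |
| Monday's | 12.0 | 26 | 0 | 4 | 0 | 73 |
| Monday's | 15.0 | 16 | 0 | 2 | 0 | 83 |
| Monday's | 20.0 | 1 | 0 | 7 | 4 | 92 |
| Sunday's | 1.50 | 90 | 0 | 0 | 1 | 9 |
| Sunday's | 3.00 | 77 | 2 | 0 | 0 | 21 |
| Sunday's | 6.00 | 53 | 0 | 0 | 0 | 44 |
| Sunday's | 12.0 | 21 | 0 | 3 | 1 | 75 |
| Sunday's | 20.0 | 5 | 3 | 9 | 0 | 87 |

(each reading ± 1.5 percentage points)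

- the earlier runs were read with a standard deviation of 1.5 percentage points

- which of these there is most of at the end, counted by the substrate in it, autumn (catalyst intermediate C / catalyst intermediate B / target / substrate / isomer of the product)
- which of these there is most of at the end, counted by the substrate in it, spring (catalyst intermediate C / catalyst intermediate B / target / substrate / isomer of the product)
- amount of the one of these that there is most of at the end, in percent of the substrate charged, autumn
- amount of the one of these that there is most of at the end, in percent of the substrate charged, spring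

Take the main step first. Its measure is the turnover time (inverse turnover frequency): elapsed time per substrate consumed per catalyst charged. Wednesday's run converts 82.0% in 20.0 min, which is 0.244 min per turn. Sunday's run converts 79.0% in 12.0 min, or 0.152 min per turn.

Partner falls as substrate reacts, so its curve is replaced by its mean, the charge less half of what has reacted: 0.0248 M and 0.0481 M. My reading of these two runs is a turnover time of 0.0540 min, multiplied by one plus 0.0873 M over c(partner). For Monday's run, which did not enter this reading, it gives 14.3 min to reach the 84.0% conversion read at 15.0 min.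

With partner held at its charge, my reckoning puts autumn at that conversion of 82.0% after 17.3 min and spring after 9.58 min. Adding partner's fall gives 22.1 min for autumn and 10.2 min for spring. In autumn, averaging over partner's steady fall in place of taking its mean gives 23.1 min, which is 1.000 min longer.

Now add isomer. Sunday's run read 9% isomer at 20.0 min, 8.00 min past its reading of 79.0% conversion, which is taken here as standing in for 82.0%. By my reckoning, spring has 19.8 min left after 82.0% conversion and autumn 7.86 min: this time left is the standing time. In proportion, isomer comes to 22.3% in spring and 8.84% in autumn. My figure for target is therefore 77.7% in spring and 91.2% in autumn, before any remaining substrate is subtracted.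

The forecast answers target for autumn and target for spring, at 82% and 72%, figures that differ from mine. Of the erosion of target in spring it says: “Extrapolating this is the main uncertainty.”

The flasks give target in autumn, at 89.0%, and target in spring, at 72.0%.

    substrate + free catalyst → catalyst intermediate A (k = 59.0 L mol⁻¹ s⁻¹)
    catalyst intermediate A → catalyst intermediate B (k = 0.470 s⁻¹)
    partner + catalyst intermediate B ⇌ catalyst intermediate C (K = 42.0 L mol⁻¹, k = 4.40 L mol⁻¹ s⁻¹)
    catalyst intermediate C ⇌ free catalyst + target (K = 0.220 M, k = 3.50 s⁻¹)
    target + free catalyst ⇌ isomer of the product + free catalyst, rate k5*[free catalyst]*[target] forward; the back reaction follows from the equilibrium constant (K = 7.30, k = 1.70 L mol⁻¹ s⁻¹)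
    partner → decomposed reagent (k = 5.70 × 10⁻⁵ s⁻¹)

Spring, with 19.8 min of standing time against 7.86 min in autumn, holds isomer 27.9% against 5.89%; the reckoning gave 22.3% and 8.84%. For autumn's flask with 3.4 × 10⁻⁴ M of free catalyst in place of 0.20 mM, scaling the conversion time and isomer pace by catalyst gives a standing time of 17.0 min and isomer 32.5%. At the end that flask holds isomer 30.2% and target 69.5%.

The readings are simulated for an exercise, noise included.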